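The C5' ketone is the hinge: it sits between the allylic methylene C4' and the (Z)-alkenyl carbon C6', so both of its C–C bonds are cut and the carbonyl carbon is traced to carbon monoxide. One palladium-catalysed, base-free three-component coupling joins an (E)-allylic chloride carrying the silyl-protected hydroquinone ring A (C1'–C4') to a (Z)-alkenylstannane carrying C6'–C16' and the (R)-C13' silyl ether. It forms C4'–C5' and C5'–C6' without disturbing the skipped C2'=C3' alkene or the (Z)-C6'=C7' alkene. The precursor pair is thus a primary allylic chloride and a trisubstituted (Z)-vinylstannane; global desilylation then gives the target.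

Key step: step 16

Remarks on the chemistry:
- Chain carbons are numbered C1' (benzylic) to C16'; the arene is ring A; C13' is (R) and is the only stereocentre.
- The C13' hydroxyl is carried as a triethylsilyl ether and the phenols as TBS ethers, so that one short buffered fluoride treatment should free all three.
- The propyne carbocupration is run first, on the simple homoprenyl Grignard reagent, and the vinyl iodide is carried to the end of the stannane branch.
- Commercial inputs: o-cresol, prenyl bromide, 5-bromo-2-methylpent-2-ene, propyne, 3-methylbut-2-enal and carbon monoxide.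

**Ring A branch (allylic chloride)**

Step 1
Reactants: 1 o-cresol; 2 prenyl bromide (1-bromo-3-methylbut-2-ene)
Product: 4 2-methyl-6-(3-methylbut-2-enyl)phenol, via sodium 2-methylphenoxide 3 (not isolated)
Conditions: NaH, toluene, 0 °C to rt; then 2, rt
Reagents that add atoms: none
Why: In toluene the sodium phenoxide reacts as a tight aggregate, so the allylic bromide should be delivered to the only free ortho carbon and tautomerisation restores the phenol (ortho-selective C-allylation of a phenoxide in a non-polar medium).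

Step 2
Reactants: 4 2-methyl-6-(3-methylbut-2-enyl)phenol
Product: 5 2-methyl-6-(3-methylbut-2-enyl)cyclohexa-2,5-diene-1,4-dione
Conditions: Co(salen) (cat.), O2 (1 atm), DMF, rt
Reagents that add atoms: dioxygen, O=O
Why: Co(salen) binds O2 and should oxidise the 2,6-disubstituted phenol through its phenoxyl radical at the open para position to the p-benzoquinone, the isolated alkene being inert (cobalt–salen-catalysed aerobic phenol-to-quinone oxidation).

Step 3
Reactants: 5 2-methyl-6-(3-methylbut-2-enyl)cyclohexa-2,5-diene-1,4-dione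
Product: 6 2-methyl-6-(3-methylbut-2-enyl)benzene-1,4-diol
Conditions: Na2S2O4, EtOAc/H2O, rt, argon
Reagents that add atoms: none
Why: Dithionite should reduce the quinone to the hydroquinone by two-electron transfer without touching the alkene (quinone reduction).

Step 4
Reactants: 6 2-methyl-6-(3-methylbut-2-enyl)benzene-1,4-diol
Product: 7 1,4-bis(tert-butyldimethylsilyloxy)-2-methyl-6-(3-methylbut-2-enyl)benzene
Conditions: TBSOTf, 2,6-lutidine, CH2Cl2, 0 °C
Reagents that add atoms: tert-butyldimethylsilyl trifluoromethanesulfonate, CC(C)(C)[Si](C)(C)OS(=O)(=O)C(F)(F)F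
Why: The silyl triflate with a hindered pyridine base should silylate both phenols, including the one flanked by two ortho substituents, which blocks air oxidation and later keeps the phenol oxygen off the allylpalladium (silyl ether formation).

Step 5
Reactants: 7 1,4-bis(tert-butyldimethylsilyloxy)-2-methyl-6-(3-methylbut-2-enyl)benzene
Product: 8 (E)-4-[2,5-bis(tert-butyldimethylsilyloxy)-3-methylphenyl]-2-methylbut-2-en-1-ol
Conditions: SeO2 (cat.), t-BuOOH, salicylic acid (cat.), CH2Cl2, 0 °C to rt
Reagents that add atoms: tert-butyl hydroperoxide, CC(C)(C)OO (oxygen passed on through selenium dioxide, O=[Se]=O)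
Why: SeO2, turned over by t-BuOOH, should attack the trisubstituted alkene by an ene reaction and [2,3]-sigmatropic shift and hydroxylate the methyl group trans to the chain, giving the (E)-allylic alcohol (catalytic Riley allylic oxidation); any co-formed enal is removed on silica.

Step 6
Reactants: 8 (E)-4-[2,5-bis(tert-butyldimethylsilyloxy)-3-methylphenyl]-2-methylbut-2-en-1-ol
Product: 10 (E)-4-[2,5-bis(tert-butyldimethylsilyloxy)-3-methylphenyl]-2-methylbut-2-enyl chloride, via allylic mesylate 9 (not isolated)
Conditions: MsCl, LiCl, 2,4,6-collidine, DMF, 0 °C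
Reagents that add atoms: lithium chloride, [Li+].[Cl-]; methanesulfonyl chloride, CS(=O)(=O)Cl (builds 9; its chloride joins the chloride pool)
Why: The primary allylic mesylate formed in situ should be displaced by chloride in a direct SN2 reaction at CH2, so neither the position nor the (E) geometry of the alkene changes (mesylation–chloride displacement), and no electrophilic chlorine meets the electron-rich ring A.

**Stannane branch**

Step 7
Reactants: 11 5-bromo-2-methylpent-2-ene; 12 propyne
Product: 16 (Z)-1-iodo-2,6-dimethylhepta-1,5-diene, via Grignard reagent 13 (not isolated), via alkylcopper 14 (not isolated), via alkenylcopper 15 (not isolated)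
Conditions: Mg, Et2O, reflux; CuBr·SMe2, Et2O/Me2S, −45 °C; propyne, −25 °C; I2, THF, −78 to 0 °C
Reagents that add atoms: iodine, II
Why: The Grignard-derived organocopper should add syn across propyne with copper at the terminal carbon (Normant carbocupration), and iodinolysis of the alkenylcopper with retention places the chain cis to iodine, giving the (Z)-iodide.

Step 8
Reactants: 16 (Z)-1-iodo-2,6-dimethylhepta-1,5-diene
Product: 17 (2E,6Z)-7-iodo-2,6-dimethylhepta-2,6-dien-1-ol
Conditions: SeO2 (cat.), t-BuOOH, salicylic acid (cat.), CH2Cl2, 0 °C to rt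
Reagents that add atoms: tert-butyl hydroperoxide, CC(C)(C)OO (oxygen passed on through selenium dioxide, O=[Se]=O)
Why: In the same catalytic Riley oxidation the gem-dimethyl alkene is far more nucleophilic than the iodine-bearing alkene, so only its (E)-methyl group should be hydroxylated.

Step 9
Reactants: 17 (2E,6Z)-7-iodo-2,6-dimethylhepta-2,6-dien-1-ol
Product: 18 (1Z,5E)-7-bromo-1-iodo-2,6-dimethylhepta-1,5-diene
Conditions: CBr4, PPh3, CH2Cl2, 0 °C
Reagents that add atoms: tetrabromomethane, BrC(Br)(Br)Br
Why: The Appel reaction should convert the primary allylic alcohol into the bromide by SN2 displacement of the oxyphosphonium group under neutral conditions that leave both alkene geometries and the vinyl iodide alone.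

Step 10
Reactants: 19 3-methylbut-2-enal
Product: 20 2-(2-methylprop-1-enyl)-1,3-dithiane
Conditions: propane-1,3-dithiol, BF3·OEt2 (cat.), CH2Cl2, −20 °C
Reagents that add atoms: propane-1,3-dithiol, SCCCS
Why: Lewis acid-catalysed dithioacetalisation of the aldehyde should prevail because the β,β-dimethyl substitution disfavours conjugate addition of the thiol.

Step 11
Reactants: 20 2-(2-methylprop-1-enyl)-1,3-dithiane; 18 (1Z,5E)-7-bromo-1-iodo-2,6-dimethylhepta-1,5-diene
Product: 22 2-[(2E,6Z)-7-iodo-2,6-dimethylhepta-2,6-dienyl]-2-(2-methylprop-1-enyl)-1,3-dithiane, via 2-lithiodithiane 21 (not isolated)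
Conditions: n-BuLi (0.95 equiv), THF, −78 to −25 °C; then 18, −78 to −20 °C
Reagents that add atoms: none
Why: Deprotonation at C2 gives a sulfur-stabilised allyl anion that should be alkylated by the primary allylic bromide at the dithiane carbon, the γ-terminus being tertiary and hindered (Corey–Seebach umpolung); the slight deficit of n-BuLi leaves no base to attack the vinyl iodide.

Step 12
Reactants: 22 2-[(2E,6Z)-7-iodo-2,6-dimethylhepta-2,6-dienyl]-2-(2-methylprop-1-enyl)-1,3-dithiane
Product: 23 (6E,10Z)-11-iodo-2,6,10-trimethylundeca-2,6,10-trien-4-one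
Conditions: MeI, CaCO3, MeCN/H2O (9:1), 40 °C
Reagents that add atoms: water, O
Why: S-Methylation turns the dithiane sulfur into a leaving group and water captures the thionium ion, while CaCO3 keeps the medium near neutral so that the C6=C7 alkene should not move into conjugation (alkylative dithiane hydrolysis).

Step 13
Reactants: 23 (6E,10Z)-11-iodo-2,6,10-trimethylundeca-2,6,10-trien-4-one
Product: 24 (4R,6E,10Z)-11-iodo-2,6,10-trimethylundeca-2,6,10-trien-4-ol
Conditions: (S)-2-methyl-CBS-oxazaborolidine, catecholborane, toluene, −78 °C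
Reagents that add atoms: none
Why: In the Corey–Bakshi–Shibata reduction the ketone should bind the (S)-oxazaborolidine–borane complex through the lone pair anti to the bulkier isobutenyl group, and intramolecular hydride delivery to one face then sets (R)-C4, the later C13'.

Step 14
Reactants: 24 (4R,6E,10Z)-11-iodo-2,6,10-trimethylundeca-2,6,10-trien-4-ol
Product: 25 triethyl{[(4R,6E,10Z)-11-iodo-2,6,10-trimethylundeca-2,6,10-trien-4-yl]oxy}silane
Conditions: TESCl, imidazole, CH2Cl2, 0 °C
Reagents that add atoms: chlorotriethylsilane, CC[Si](Cl)(CC)CC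
Why: Silylation of the secondary alcohol (silyl ether formation) should be clean, and the triethylsilyl group is chosen because it later leaves under the same mild fluoride conditions as the aryl silyl ethers.

Step 15
Reactants: 25 triethyl{[(4R,6E,10Z)-11-iodo-2,6,10-trimethylundeca-2,6,10-trien-4-yl]oxy}silane
Product: 27 tributyl[(1Z,5E,8R)-2,6,10-trimethyl-8-(triethylsilyloxy)undeca-1,5,9-trienyl]stannane, via alkenyllithium 26 (not isolated)
Conditions: t-BuLi (2.1 equiv), Et2O, −78 °C; Bu3SnCl, −78 °C to rt
Reagents that add atoms: tributyltin chloride, CCCC[Sn](Cl)(CCCC)CCCC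
Why: Iodine–lithium exchange at −78 °C should give the configurationally stable (Z)-alkenyllithium, which is stannylated with retention (halogen–metal exchange and electrophilic trapping).

**Union and end game**

Step 16
Reactants: 10 (E)-4-[2,5-bis(tert-butyldimethylsilyloxy)-3-methylphenyl]-2-methylbut-2-enyl chloride; 27 tributyl[(1Z,5E,8R)-2,6,10-trimethyl-8-(triethylsilyloxy)undeca-1,5,9-trienyl]stannane; 28 carbon monoxide
Product: 29 (2E,6Z,10E,13R)-1-[2,5-bis(tert-butyldimethylsilyloxy)-3-methylphenyl]-3,7,11,15-tetramethyl-13-(triethylsilyloxy)hexadeca-2,6,10,14-tetraen-5-one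
Conditions: Pd2(dba)3·CHCl3 (cat.), AsPh3, CO (3 atm), THF, 50 °C
Reagents that add atoms: none
Why: Zerovalent palladium ionises the primary allylic chloride 10 to an allylpalladium chloride, CO inserts into the Pd–C bond at the unsubstituted terminus C4' to give a β,γ-unsaturated acylpalladium, the alkenyl group of 27 passes from tin to palladium with retention, and reductive elimination releases ketone 29 and returns the catalyst. The closest known reaction type is the palladium-catalysed carbonylative cross-coupling of allylic chlorides with alkenylstannanes to allyl alkenyl ketones (carbonylative Stille coupling). No ring is closed and no stereocentre is created; C13' is a spectator. The step needs acylation at C4' and not at C2', retention of (E)-C2'=C3' and (Z)-C6'=C7', CO uptake ahead of direct allyl–alkenyl coupling, and no drift of the C2'=C3' alkene into conjugation. These should be secured by the preference of palladium for the CH2 terminus over the CH(CH2Ar) terminus, the syn allyl complex formed from the (E)-chloride, stereoretentive tin-to-palladium transfer, CO pressure with the weakly bound AsPh3 ligand, and the neutral, base-free medium. The silyl ethers on ring A keep the phenol oxygen off the allylpalladium, and the C13' silyl ether keeps the alcohol away from the acylpalladium.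

Step 17
Reactants: 29 (2E,6Z,10E,13R)-1-[2,5-bis(tert-butyldimethylsilyloxy)-3-methylphenyl]-3,7,11,15-tetramethyl-13-(triethylsilyloxy)hexadeca-2,6,10,14-tetraen-5-one
Product: 30 2-[(2E,6Z,10E,13R)-13-hydroxy-3,7,11,15-tetramethyl-5-oxohexadeca-2,6,10,14-tetraenyl]-6-methylbenzene-1,4-diol (target)
Conditions: Bu4NF, AcOH, THF (degassed), 0 °C to rt, argon
Reagents that add atoms: none
Why: Fluoride should cleave the two aryl Si–O bonds and the triethylsilyl ether, with acetic acid buffering phenoxide and fluoride basicity so that the skipped enone is not conjugated and, under argon, the hydroquinone is not oxidised (fluoride desilylation).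

**Compound list**

1 | o-cresol | Cc1ccccc1O | starting material
2 | prenyl bromide (1-bromo-3-methylbut-2-ene) | CC(C)=CCBr | starting material
3 | sodium 2-methylphenoxide | Cc1ccccc1[O-].[Na+] | intermediate (not isolated)
4 | 2-methyl-6-(3-methylbut-2-enyl)phenol | CC(C)=CCc1cccc(C)c1O | intermediate
5 | 2-methyl-6-(3-methylbut-2-enyl)cyclohexa-2,5-diene-1,4-dione | CC(C)=CCC1=CC(=O)C=C(C)C1=O | intermediate
6 | 2-methyl-6-(3-methylbut-2-enyl)benzene-1,4-diol | CC(C)=CCc1cc(O)cc(C)c1O | intermediate
7 | 1,4-bis(tert-butyldimethylsilyloxy)-2-methyl-6-(3-methylbut-2-enyl)benzene | CC(C)=CCc1cc(O[Si](C)(C)C(C)(C)C)cc(C)c1O[Si](C)(C)C(C)(C)C | intermediate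
8 | (E)-4-[2,5-bis(tert-butyldimethylsilyloxy)-3-methylphenyl]-2-methylbut-2-en-1-ol | OC/C(C)=C/Cc1cc(O[Si](C)(C)C(C)(C)C)cc(C)c1O[Si](C)(C)C(C)(C)C | intermediate
9 | (E)-4-[2,5-bis(tert-butyldimethylsilyloxy)-3-methylphenyl]-2-methylbut-2-enyl methanesulfonate | CS(=O)(=O)OC/C(C)=C/Cc1cc(O[Si](C)(C)C(C)(C)C)cc(C)c1O[Si](C)(C)C(C)(C)C | intermediate (not isolated)
10 | (E)-4-[2,5-bis(tert-butyldimethylsilyloxy)-3-methylphenyl]-2-methylbut-2-enyl chloride | ClC/C(C)=C/Cc1cc(O[Si](C)(C)C(C)(C)C)cc(C)c1O[Si](C)(C)C(C)(C)C | intermediate (key-step precursor)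
11 | 5-bromo-2-methylpent-2-ene | CC(C)=CCCBr | starting material
12 | propyne | CC#C | starting material
13 | (4-methylpent-3-enyl)magnesium bromide | CC(C)=CCC[Mg]Br | intermediate (not isolated)
14 | (4-methylpent-3-enyl)copper, as its MgBr2 complex | CC(C)=CCC[Cu] | intermediate (not isolated)
15 | [(Z)-2,6-dimethylhepta-1,5-dienyl]copper | CC(C)=CCC/C(C)=C\[Cu] | intermediate (not isolated)
16 | (Z)-1-iodo-2,6-dimethylhepta-1,5-diene | CC(C)=CCC/C(C)=C\I | intermediate
17 | (2E,6Z)-7-iodo-2,6-dimethylhepta-2,6-dien-1-ol | OC/C(C)=C/CC/C(C)=C\I | intermediate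
18 | (1Z,5E)-7-bromo-1-iodo-2,6-dimethylhepta-1,5-diene | BrC/C(C)=C/CC/C(C)=C\I | intermediate
19 | 3-methylbut-2-enal | CC(C)=CC=O | starting material
20 | 2-(2-methylprop-1-enyl)-1,3-dithiane | CC(C)=CC1SCCCS1 | intermediate
21 | 2-lithio-2-(2-methylprop-1-enyl)-1,3-dithiane | [Li]C1(C=C(C)C)SCCCS1 | intermediate (not isolated)
22 | 2-[(2E,6Z)-7-iodo-2,6-dimethylhepta-2,6-dienyl]-2-(2-methylprop-1-enyl)-1,3-dithiane | CC(C)=CC1(C/C(C)=C/CC/C(C)=C\I)SCCCS1 | intermediate
23 | (6E,10Z)-11-iodo-2,6,10-trimethylundeca-2,6,10-trien-4-one | CC(C)=CC(=O)C/C(C)=C/CC/C(C)=C\I | intermediate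
24 | (4R,6E,10Z)-11-iodo-2,6,10-trimethylundeca-2,6,10-trien-4-ol | CC(C)=C[C@H](O)C/C(C)=C/CC/C(C)=C\I | intermediate
25 | triethyl{[(4R,6E,10Z)-11-iodo-2,6,10-trimethylundeca-2,6,10-trien-4-yl]oxy}silane | CC(C)=C[C@H](O[Si](CC)(CC)CC)C/C(C)=C/CC/C(C)=C\I | intermediate
26 | [(1Z,5E,8R)-2,6,10-trimethyl-8-(triethylsilyloxy)undeca-1,5,9-trienyl]lithium | CC(C)=C[C@H](O[Si](CC)(CC)CC)C/C(C)=C/CC/C(C)=C\[Li] | intermediate (not isolated)
27 | tributyl[(1Z,5E,8R)-2,6,10-trimethyl-8-(triethylsilyloxy)undeca-1,5,9-trienyl]stannane | CC(C)=C[C@H](O[Si](CC)(CC)CC)C/C(C)=C/CC/C(C)=C\[Sn](CCCC)(CCCC)CCCC | intermediate (key-step precursor)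
28 | carbon monoxide | [C-]#[O+] | starting material
29 | (2E,6Z,10E,13R)-1-[2,5-bis(tert-butyldimethylsilyloxy)-3-methylphenyl]-3,7,11,15-tetramethyl-13-(triethylsilyloxy)hexadeca-2,6,10,14-tetraen-5-one | CC(C)=C[C@H](O[Si](CC)(CC)CC)C/C(C)=C/CC/C(C)=C\C(=O)C/C(C)=C/Cc1cc(O[Si](C)(C)C(C)(C)C)cc(C)c1O[Si](C)(C)C(C)(C)C | intermediate (key-step product)
30 | 2-[(2E,6Z,10E,13R)-13-hydroxy-3,7,11,15-tetramethyl-5-oxohexadeca-2,6,10,14-tetraenyl]-6-methylbenzene-1,4-diol | CC(C)=C[C@H](O)C/C(C)=C/CC/C(C)=C\C(=O)C/C(C)=C/Cc1cc(O)cc(C)c1O | target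

**Step count and risk**

Total step count: 17. Longest linear sequence: 10 steps (steps 7, 8, 9, 11, 12, 13, 14, 15, 16, 17).

Most likely to fail, step 16: direct allyl–alkenyl coupling may outrun CO uptake, syn/anti exchange of the 2-methyl-substituted allylpalladium may erode the (E)-C2'=C3' geometry, or β-hydride loss may give a diene. The fallback drops the carbonylation and builds the ketone by addition and oxidation; it sets out from chloride 10 and iodide 25 and returns at ketone 29. Chloride 10 is alkylated with 2-lithio-1,3-dithiane (THF, −78 to −20 °C) to give 2-[(E)-4-[2,5-bis(tert-butyldimethylsilyloxy)-3-methylphenyl]-2-methylbut-2-enyl]-1,3-dithiane F1. Hydrolysis with MeI and CaCO3 in aqueous MeCN gives the β,γ-unsaturated aldehyde (E)-5-[2,5-bis(tert-butyldimethylsilyloxy)-3-methylphenyl]-3-methylpent-3-enal F2, which is used crude. Nozaki–Hiyama–Kishi coupling of F2 with iodide 25 (CrCl2, NiCl2 cat., DMF/THF), a non-basic addition that keeps the (Z)-alkene, gives the C5' carbinol F3 as both epimers. Dess–Martin periodinane with NaHCO3 oxidises F3 to 29.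

Second, step 13: facial discrimination may be poor because both ketone flanks are unsaturated and of similar size. The fallback replaces asymmetric reduction by resolution; it sets out from enone 23 and returns at alcohol 24. Luche reduction (NaBH4, CeCl3·7H2O, MeOH, −78 °C) gives the racemic alcohol (6E,10Z)-11-iodo-2,6,10-trimethylundeca-2,6,10-trien-4-ol F4. Esterification with (S)-2-methoxy-2-phenylacetic acid (DCC, DMAP, CH2Cl2) gives two diastereomeric esters that are separated on silica: the (4R)-ester (4R,6E,10Z)-11-iodo-2,6,10-trimethylundeca-2,6,10-trien-4-yl (S)-2-methoxy-2-phenylacetate F5 and its (4S)-diastereomer F6, which is set aside. Methanolysis of F5 (K2CO3, MeOH) gives 24.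

Third, step 17: during the time the C13' silyl ether needs, the C2'=C3' alkene may migrate into conjugation with the C5' ketone or the freed hydroquinone may be oxidised. The fallback changes the protecting-group plan so that only two aryl silyl ethers remain at the end; it sets out from alcohol 24 and returns at target 30. Without silylation, 24 is converted through its lithium alkoxide (t-BuLi, 3.1 equiv, Et2O, −78 °C; then Bu3SnCl) into the hydroxy stannane (4R,6E,10Z)-2,6,10-trimethyl-11-(tributylstannyl)undeca-2,6,10-trien-4-ol F7. The same three-component coupling of F7 with 10 and CO gives the bis(tert-butyldimethylsilyl) ether (2E,6Z,10E,13R)-1-[2,5-bis(tert-butyldimethylsilyloxy)-3-methylphenyl]-13-hydroxy-3,7,11,15-tetramethylhexadeca-2,6,10,14-tetraen-5-one F8. Its aryl silyl ethers should fall within minutes at 0 °C with Bu4NF/AcOH under argon to give 30.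

**Further compounds**

F1 | step 16 | 2-[(E)-4-[2,5-bis(tert-butyldimethylsilyloxy)-3-methylphenyl]-2-methylbut-2-enyl]-1,3-dithiane | S1CCCSC1C/C(C)=C/Cc1cc(O[Si](C)(C)C(C)(C)C)cc(C)c1O[Si](C)(C)C(C)(C)C
F2 | step 16 | (E)-5-[2,5-bis(tert-butyldimethylsilyloxy)-3-methylphenyl]-3-methylpent-3-enal | O=CC/C(C)=C/Cc1cc(O[Si](C)(C)C(C)(C)C)cc(C)c1O[Si](C)(C)C(C)(C)C
F3 | step 16 | (2E,6Z,10E,13R)-1-[2,5-bis(tert-butyldimethylsilyloxy)-3-methylphenyl]-3,7,11,15-tetramethyl-13-(triethylsilyloxy)hexadeca-2,6,10,14-tetraen-5-ol (both C5 epimers) | CC(C)=C[C@H](O[Si](CC)(CC)CC)C/C(C)=C/CC/C(C)=C\C(O)C/C(C)=C/Cc1cc(O[Si](C)(C)C(C)(C)C)cc(C)c1O[Si](C)(C)C(C)(C)C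
F4 | step 13 | (6E,10Z)-11-iodo-2,6,10-trimethylundeca-2,6,10-trien-4-ol (racemic) | CC(C)=CC(O)C/C(C)=C/CC/C(C)=C\I
F5 | step 13 | (4R,6E,10Z)-11-iodo-2,6,10-trimethylundeca-2,6,10-trien-4-yl (S)-2-methoxy-2-phenylacetate | CC(C)=C[C@H](OC(=O)[C@@H](OC)c1ccccc1)C/C(C)=C/CC/C(C)=C\I
F6 | step 13 | (4S,6E,10Z)-11-iodo-2,6,10-trimethylundeca-2,6,10-trien-4-yl (S)-2-methoxy-2-phenylacetate | CC(C)=C[C@@H](OC(=O)[C@@H](OC)c1ccccc1)C/C(C)=C/CC/C(C)=C\I
F7 | step 17 | (4R,6E,10Z)-2,6,10-trimethyl-11-(tributylstannyl)undeca-2,6,10-trien-4-ol | CC(C)=C[C@H](O)C/C(C)=C/CC/C(C)=C\[Sn](CCCC)(CCCC)CCCC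
F8 | step 17 | (2E,6Z,10E,13R)-1-[2,5-bis(tert-butyldimethylsilyloxy)-3-methylphenyl]-13-hydroxy-3,7,11,15-tetramethylhexadeca-2,6,10,14-tetraen-5-one | CC(C)=C[C@H](O)C/C(C)=C/CC/C(C)=C\C(=O)C/C(C)=C/Cc1cc(O[Si](C)(C)C(C)(C)C)cc(C)c1O[Si](C)(C)C(C)(C)C
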